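The quinone ring is cut between C1 (the carbonyl carbon flanked by the hydroxylated C2) and C6 (the only ring CH). Read this way, C1–C4 with their O, O, alkyl, O substituents are the four carbons of a squaric-acid-derived cyclobutenone, and C5(OMe)=C6H is a 1-methoxyvinyl group on C4. Heating this 4-alkenyl-4-siloxycyclobutenone opens the four-membered ring to a dienylketene. Its 6π-electrocyclisation forges C1–C6 and, after tautomerisation, should deliver the aromatic ring with every substituent in place in one operation. Oxidation and tert-butyl ether cleavage then reveal the hydroxyquinone. The precursor is assembled from di-tert-butyl squarate by two carbonyl additions.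

Key step: step 3

Remark: the SMILES is read as 3-heptadecyl-2-hydroxy-5-methoxy-1,4-benzoquinone (unbranched seventeen-carbon chain, no stereocentre). The cyclobutenone carbons carry the locants of the quinone atoms C1–C4 they become. Di-tert-butyl squarate and 1-bromoheptadecane are taken as purchasable.

Step 1
Reactants: 1 di-tert-butyl squarate (3,4-di-tert-butoxycyclobut-3-ene-1,2-dione); 2 methyl vinyl ether
Product: 5 2,3-di-tert-butoxy-4-(1-methoxyethenyl)-4-(trimethylsilyloxy)cyclobut-2-en-1-one (racemic), via 1-methoxyvinyllithium 3 (not isolated), via lithium alkoxide 4 (not isolated)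
Conditions: 2, t-BuLi, THF, −78 → 0 °C; then added to 1, THF, −78 °C; then TMSCl, −78 → 0 °C
Reagents that add atoms: chlorotrimethylsilane (TMSCl), C[Si](C)(C)Cl
Why: α-Lithiated methyl vinyl ether is a hard acyl-anion equivalent that should add 1,2 to one of the two equivalent carbonyl groups of the squaric ester at −78 °C (inverse addition keeps double addition down), and the tertiary lithium alkoxide is capped by O-silylation in the same flask, the new quaternary carbon C4 forming as a racemate that is erased in step 3 (organolithium 1,2-addition to a squarate ester, then silyl ether formation).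

Step 2
Reactants: 5 2,3-di-tert-butoxy-4-(1-methoxyethenyl)-4-(trimethylsilyloxy)cyclobut-2-en-1-one; 6 1-bromoheptadecane
Product: 10 2-tert-butoxy-3-heptadecyl-4-(1-methoxyethenyl)-4-(trimethylsilyloxy)cyclobut-2-en-1-one (racemic), via heptadecylmagnesium bromide 7 (not isolated), via bromomagnesium alkoxide 8 (not isolated), via tertiary trifluoroacetate 9 (not isolated)
Conditions: 6, Mg, THF, 50 °C; then 5, THF, −78 → −20 °C; then pyridine, (CF3CO)2O, −78 → 0 °C; aq NaHCO3
Reagents that add atoms: none
Why: Grignard 1,2-addition to the remaining vinylogous-ester carbonyl gives tertiary alkoxide 8 (both diastereomers serve), whose trifluoroacetate 9 should ionise to an oxygen-stabilised cyclobutenyl cation that loses isobutene from the distal tert-butoxy group, a 1,3-carbonyl transposition of the Stork–Danheiser type that is standard for squarate adducts and places heptadecyl on C3 and the surviving tert-butoxy group on C2, while pyridine buffering protects the enol ether and the silyl ether and a competing conjugate addition–elimination would lead to the same product.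

Step 3
Reactants: 10 2-tert-butoxy-3-heptadecyl-4-(1-methoxyethenyl)-4-(trimethylsilyloxy)cyclobut-2-en-1-one
Product: 13 2-tert-butoxy-3-heptadecyl-5-methoxy-4-(trimethylsilyloxy)phenol, via dienylketene 11 (not isolated), via cyclohexadienone 12 (not isolated)
Conditions: toluene (degassed, 0.02 M), 110 °C
Reagents that add atoms: none
Why: Heating should trigger the thermally allowed conrotatory 4π-electrocyclic opening of the cyclobutenone C1–C4 bond, in which the electron-donating siloxy group on C4 rotates outward (torquoselectivity) and so places the 1-methoxyvinyl group cis to the ketene-bearing carbon in dienylketene 11. Disrotatory 6π-electrocyclisation of 11 then joins the ketene carbon C1 to the vinyl CH2 terminus C6, closing the six-membered carbocycle as cyclohexa-2,4-dienone 12, whose enolisation aromatises it to phenol 13. The closest known reaction type is the thermal ring expansion of 4-alkenyl-4-hydroxy- or 4-siloxycyclobutenones to hydroquinone derivatives (Moore–Liebeskind rearrangement). No stereocentre is created and the only stereocentre of 10 is destroyed. The selectivities needed are the outward rotation of the oxygen substituent, secured by the C4 siloxy donor, and the substitution pattern of the arene, which is fixed because every ring atom of 13 derives from one defined atom of 10; dilute, degassed, nucleophile-free conditions should keep the ketene from dimerising or being trapped.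

Step 4
Reactants: 13 2-tert-butoxy-3-heptadecyl-5-methoxy-4-(trimethylsilyloxy)phenol
Product: 15 Irisoquin-B (3-heptadecyl-2-hydroxy-5-methoxycyclohexa-2,5-diene-1,4-dione), via tert-butoxyquinone 14 (not isolated)
Conditions: (NH4)2Ce(NO3)6, MeCN–H2O, 0 °C; extractive work-up; then CF3CO2H, CH2Cl2, 0 °C → rt
Reagents that add atoms: none
Why: Tetravalent cerium should oxidise the para-siloxyphenol (the silyl group is lost hydrolytically) to 1,4-benzoquinone 14, whose ring is no longer open to Friedel–Crafts tert-butylation, and trifluoroacetic acid then removes the tert-butyl group of the C2 vinylogous ester by E1 loss of isobutene while the methyl vinylogous ester at C5, which cannot ionise, stays (oxidation of a hydroquinone derivative to a quinone, then acidolysis of a tert-butyl ether).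

Compound list
1 | di-tert-butyl squarate (3,4-di-tert-butoxycyclobut-3-ene-1,2-dione) | CC(C)(C)OC1=C(OC(C)(C)C)C(=O)C1=O | starting material
2 | methyl vinyl ether (methoxyethene) | COC=C | starting material
3 | 1-methoxyvinyllithium | [Li]C(=C)OC | intermediate
4 | lithium 2,3-di-tert-butoxy-1-(1-methoxyethenyl)-4-oxocyclobut-2-en-1-olate (racemic) | COC(=C)C1(O[Li])C(OC(C)(C)C)=C(OC(C)(C)C)C1=O | intermediate
5 | 2,3-di-tert-butoxy-4-(1-methoxyethenyl)-4-(trimethylsilyloxy)cyclobut-2-en-1-one (racemic) | COC(=C)C1(O[Si](C)(C)C)C(OC(C)(C)C)=C(OC(C)(C)C)C1=O | intermediate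
6 | 1-bromoheptadecane | CCCCCCCCCCCCCCCCCBr | starting material
7 | heptadecylmagnesium bromide | CCCCCCCCCCCCCCCCC[Mg]Br | intermediate
8 | bromomagnesium 2,3-di-tert-butoxy-1-heptadecyl-4-(1-methoxyethenyl)-4-(trimethylsilyloxy)cyclobut-2-en-1-olate (racemic, mixture of diastereomers) | CCCCCCCCCCCCCCCCCC1(O[Mg]Br)C(OC(C)(C)C)=C(OC(C)(C)C)C1(O[Si](C)(C)C)C(=C)OC | intermediate
9 | 2,3-di-tert-butoxy-1-heptadecyl-4-(1-methoxyethenyl)-4-(trimethylsilyloxy)cyclobut-2-en-1-yl trifluoroacetate (racemic, mixture of diastereomers) | CCCCCCCCCCCCCCCCCC1(OC(=O)C(F)(F)F)C(OC(C)(C)C)=C(OC(C)(C)C)C1(O[Si](C)(C)C)C(=C)OC | intermediate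
10 | 2-tert-butoxy-3-heptadecyl-4-(1-methoxyethenyl)-4-(trimethylsilyloxy)cyclobut-2-en-1-one (racemic) | CCCCCCCCCCCCCCCCCC1=C(OC(C)(C)C)C(=O)C1(O[Si](C)(C)C)C(=C)OC | intermediate
11 | (3E)-2-tert-butoxy-3-heptadecyl-5-methoxy-4-(trimethylsilyloxy)hexa-1,3,5-trien-1-one (dienylketene, 1-methoxyvinyl group cis to the ketene-bearing carbon) | O=C=C(OC(C)(C)C)/C(CCCCCCCCCCCCCCCCC)=C(O[Si](C)(C)C)\C(=C)OC | intermediate
12 | 2-tert-butoxy-3-heptadecyl-5-methoxy-4-(trimethylsilyloxy)cyclohexa-2,4-dien-1-one | CCCCCCCCCCCCCCCCCC1=C(OC(C)(C)C)C(=O)CC(OC)=C1O[Si](C)(C)C | intermediate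
13 | 2-tert-butoxy-3-heptadecyl-5-methoxy-4-(trimethylsilyloxy)phenol | CCCCCCCCCCCCCCCCCc1c(OC(C)(C)C)c(O)cc(OC)c1O[Si](C)(C)C | intermediate
14 | 2-tert-butoxy-3-heptadecyl-5-methoxycyclohexa-2,5-diene-1,4-dione | CCCCCCCCCCCCCCCCCC1=C(OC(C)(C)C)C(=O)C=C(OC)C1=O | intermediate
15 | Irisoquin-B (3-heptadecyl-2-hydroxy-5-methoxycyclohexa-2,5-diene-1,4-dione) | CCCCCCCCCCCCCCCCCC1=C(O)C(=O)C=C(OC)C1=O | target

Total step count: 4
Longest linear sequence: 4 steps (1 → 5 → 10 → 13 → 15)

Steps most likely to fail

Step 2. The ionisation may destroy the 1-methoxyvinyl enol ether (protonation and hydrolysis to an acetyl group, or C-acylation by the anhydride), and the liberated trifluoroacetic acid may strip the second tert-butyl group or the silyl ether. The fallback carries the two-carbon unit as a plain vinyl group through the ionisation and introduces the C5 methoxy group at the quinone stage; it sets out from compound 1 and returns at compound 14. Vinylmagnesium bromide (CH2=CHMgBr, THF, −78 °C) followed by TMSCl should give 2,3-di-tert-butoxy-4-ethenyl-4-(trimethylsilyloxy)cyclobut-2-en-1-one F1. Addition of 7 and the same pyridine-buffered trifluoroacetic anhydride ionisation, now without an acid-labile enol ether, should give 2-tert-butoxy-4-ethenyl-3-heptadecyl-4-(trimethylsilyloxy)cyclobut-2-en-1-one F2. Thermolysis in toluene at 110 °C (the same ring opening and 6π closure) should give 2-tert-butoxy-3-heptadecyl-4-(trimethylsilyloxy)phenol F3, and (NH4)2Ce(NO3)6 should oxidise it to 2-tert-butoxy-3-heptadecylcyclohexa-2,5-diene-1,4-dione F4. ZnCl2-promoted conjugate addition of methanol to F4 should occur at C5, the β-carbon of the C1 enone, because the C4 carbonyl is deactivated as a vinylogous ester by the C2 tert-butoxy group. This gives 2-tert-butoxy-3-heptadecyl-5-methoxybenzene-1,4-diol F5, which Ag2O should oxidise to compound 14.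

Step 3. At 110 °C, thermal loss of isobutene from the tert-butyl enol ether, or dimerisation or trapping of the ketene before 6π closure, may compete with the ring expansion. The fallback triggers the ring opening by oxyanion acceleration at low temperature instead of neutral thermolysis; it sets out from compound 10 and returns at compound 14. Bu4NF buffered with AcOH (THF, 0 °C) should give 2-tert-butoxy-3-heptadecyl-4-hydroxy-4-(1-methoxyethenyl)cyclobut-2-en-1-one F6. Its potassium alkoxide (KN(SiMe3)2, THF, −78 → 20 °C) should undergo the charge-accelerated conrotatory opening known from squarate cascade chemistry, with the oxido group rotating outward, followed by 6π closure. After an NH4Cl quench this gives 2-tert-butoxy-3-heptadecyl-5-methoxybenzene-1,4-diol F5, which (NH4)2Ce(NO3)6 should oxidise to compound 14.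

Step 4. Aqueous acidic tetravalent cerium may over-oxidise the electron-rich ring or hydrolyse the C5 methyl vinylogous ester, and the subsequent acidolysis may then be unselective. The fallback inverts the order (deprotection on the arene, then oxidation by oxygen alone); it sets out from compound 13 and returns at compound 15. CF3CO2H with thioanisole as cation scavenger (CH2Cl2, 0 °C) should remove both the tert-butyl and the trimethylsilyl group to give 3-heptadecyl-5-methoxybenzene-1,2,4-triol F7. Stirring F7 in methanol under air should autoxidise the hydroxyhydroquinone to compound 15.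

Further compounds
F1 | step 2 | 2,3-di-tert-butoxy-4-ethenyl-4-(trimethylsilyloxy)cyclobut-2-en-1-one (racemic) | C=CC1(O[Si](C)(C)C)C(OC(C)(C)C)=C(OC(C)(C)C)C1=O
F2 | step 2 | 2-tert-butoxy-4-ethenyl-3-heptadecyl-4-(trimethylsilyloxy)cyclobut-2-en-1-one (racemic) | CCCCCCCCCCCCCCCCCC1=C(OC(C)(C)C)C(=O)C1(O[Si](C)(C)C)C=C
F3 | step 2 | 2-tert-butoxy-3-heptadecyl-4-(trimethylsilyloxy)phenol | CCCCCCCCCCCCCCCCCc1c(OC(C)(C)C)c(O)ccc1O[Si](C)(C)C
F4 | step 2 | 2-tert-butoxy-3-heptadecylcyclohexa-2,5-diene-1,4-dione | CCCCCCCCCCCCCCCCCC1=C(OC(C)(C)C)C(=O)C=CC1=O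
F5 | step 2 | 2-tert-butoxy-3-heptadecyl-5-methoxybenzene-1,4-diol | CCCCCCCCCCCCCCCCCc1c(OC(C)(C)C)c(O)cc(OC)c1O
F6 | step 3 | 2-tert-butoxy-3-heptadecyl-4-hydroxy-4-(1-methoxyethenyl)cyclobut-2-en-1-one (racemic) | CCCCCCCCCCCCCCCCCC1=C(OC(C)(C)C)C(=O)C1(O)C(=C)OC
F7 | step 4 | 3-heptadecyl-5-methoxybenzene-1,2,4-triol | CCCCCCCCCCCCCCCCCc1c(O)c(O)cc(OC)c1O
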